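The numbers were chosen freely; no experiment stands behind them.

The partner was what I counted first in theta and eta, since the catalyst and the protic impurity both take it.

    partner + free catalyst → catalyst intermediate A (k1 = 99400 M⁻¹ s⁻¹)
    substrate + catalyst intermediate A → catalyst intermediate B (k2 = 25900 M⁻¹ s⁻¹)
    catalyst intermediate B → free catalyst + target (k3 = 303 s⁻¹)
    substrate + target → side product (k4 = 147 M⁻¹ s⁻¹)
    partner + protic impurity → quenched reagent (k5 = 3890 M⁻¹ s⁻¹)
    partner + precatalyst → free catalyst + spent reagent (k6 = 250 M⁻¹ s⁻¹)

in all of them: substrate 2.0 mM; partner 3.00 mM; protic impurity 2.00 mM; time 15 s
- theta: precatalyst 5.0 µM
- eta: precatalyst 10 µM

- which of these there is most of at the end, counted by the substrate in it, theta (side product / catalyst intermediate B / target / substrate)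
- which of these there is most of at the end, counted by the substrate in it, eta (side product / catalyst intermediate B / target / substrate)
- how much there is at the end of the one of these that leads, in percent of the substrate charged: theta
- how much there is at the end of the one of these that leads, in percent of the substrate charged: eta

- percentages count the substrate that a species holds: one side product counts as two
- run time (theta): 15 s

1. The first instants. I set partner against impurity. Partner's half-life by step 5 is 0.089 s, against 9.2 min by step 6, so it goes to the impurity first. That leaves a spare c(partner) of 1.00 mM, and even the precatalyst charge of eta, 10 µM, is small beside it.

2. The budget. Each catalytic round spends one partner and makes one target, and each side product then holds a second substrate. So I defined the reach, 100%: twice the partner spare after the impurity, as a share of the substrate charged. It is the most substrate that spare partner can carry into side product. At this even value, reckoned from the charges, partner and substrate tie as limiting reagent, in both flasks.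

3. The middle. With c(partner) at the spare amount, the precatalyst wakes with a half-life of 2.77 s. One round takes 0.0327 s, the sum of its waits at those amounts. With the catalyst fully awake, the spare would last 6.53 s in theta and 3.27 s in eta. I reckoned these at the starting amounts with all the catalyst awake, so I took them as lower limits.

4. The end. Target is lost to substrate in a step I treated as pseudo-first-order, with a lifetime of 3.40 s at full substrate. That is shorter than the run, so I expected side product to lead in both flasks, below the reach, and eta to stand higher with twice the catalyst. My reckoning went no closer than that.

The forecast gave side product at 54% for theta and side product at 61% for eta, noting that “Target is steadily eaten by substrate”.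

Side product led, at 53.7% in theta and 61.4% in eta. Partner stood at 4.02% of its charge in theta at 15.0 s and 0.118% in eta. Left until 150 s, side product reached 95.4% in theta and 95.5% in eta, against a reach of 100%. A neighbour flask, like theta but with 1.2 mM of partner, has a reach of −80.0%, and at 15.0 s it held 0.217% side product.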